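Labdane numbering is used: ring A = C1–C5/C10, ring B = C5–C10, C20 = methyl on C10, C19 = ester carbon on C4, C17 = carbon on C8, C11–C16 = side chain on C9; the target is methyl (1S,4R,5S,9R,10S,12E)-1-acetoxylabda-8(17),12,14-trien-19-oate.
Enabling feature: the oxygen on C1 lies next to quaternary C10, and C9 bears C11; an alkynoate hung on O1, whose carbonyl carbon becomes C11, therefore places a C8≡C9 dienophile over a C10=C5–C6=C7 diene built on ring A.
Retrosynthetic cuts, in order: C11–C12 (allyl–alkenyl coupling); C9–H with C8=C17 (reductive allylic transposition from C17–OH); the O1–C11 lactone; C9–C10 and C7–C8 (intramolecular Diels–Alder); the O1–C11 ester; C5–C6 (vinyl addition); C1–C10 and C3–C4 (Claisen, Michael).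
Forward: ring A is made first, then the vinyl diene and the ester tether; one cycloaddition closes ring B and a temporary five-membered lactone; the lactone is opened, the side chain is coupled at C11 and the exocyclic methylene is unveiled last.
Stereochemistry: C4 from an auxiliary-controlled Michael addition; a temporary C1 carbinol from CBS reduction, relayed by the tether to C10; C5 by hydrogenation anti to C20; final C1 by oxidation and axial hydride delivery; C9 by diazene hydrogen transfer anti to C20; 12E from syn-carboalumination.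

Key step: step 9

Remark 1: in step 2 the L-valine auxiliary in THF is taken to give the (R)-quaternary centre; the sense of this addition depends on solvent and additive, and if it proved opposite the D-valine ester would be used with nothing else changed.
Remark 2: but-1-en-3-yne (23) is taken as purchasable as a stabilised solution; otherwise it is made from 1,4-dichlorobut-2-ene and KOH.

Step 1
Reactants: 1 methyl 2-methyl-3-oxopentanoate; 2 L-valine tert-butyl ester (free base)
Product: 3 methyl (2Z)-3-{[(2S)-1-tert-butoxy-3-methyl-1-oxobutan-2-yl]amino}-2-methylpent-2-enoate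
Conditions: BF3·OEt2 (cat.), toluene, reflux, Dean–Stark
Reagents that add atoms: none
Why: Acid-catalysed condensation of a β-keto ester with a primary amine (enamine formation), driven by azeotropic removal of water, should give the hydrogen-bonded (Z)-enamino ester carrying the valine auxiliary.

Step 2
Reactants: 3 enamino ester; 4 methyl acrylate
Product: 6 dimethyl (2R)-2-methyl-2-propanoylpentanedioate, via silyl ketene acetal imine 5 (not isolated)
Conditions: LiN(iPr)2, THF, −78 °C; methyl acrylate, Me3SiCl, −100 to −78 °C; then aq. citric acid, rt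
Reagents that add atoms: water, O
Why: Auxiliary-controlled asymmetric Michael addition of a lithiated chiral enamino ester to an acrylate, in which the isopropyl group of the chelated lithium aza-enolate shields one face, Me3SiCl traps the ester enolate as its silyl ketene acetal, and mild acid then hydrolyses imine and ketene acetal, setting the C4 quaternary centre and returning the auxiliary.

Step 3
Reactants: 6 keto diester
Product: 7 methyl (1R)-1,3-dimethyl-2,4-dioxocyclohexane-1-carboxylate (enolisable at C3)
Conditions: KOtBu (2.2 equiv), THF, 0 °C to rt; then 1 M HCl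
Reagents that add atoms: none
Why: Dieckmann-type intramolecular Claisen condensation, in which the ethyl ketone enolate acylates the remote ester in a six-membered closure (C1–C10) and deprotonation of the acidic 1,3-dione drives the step, while the quaternary centre has no α-hydrogen and cannot epimerise.

Step 4
Reactants: 7 dione
Product: 8 methyl (1R)-4-methoxy-1,3-dimethyl-2-oxocyclohex-3-ene-1-carboxylate
Conditions: HC(OMe)3, MeOH, TsOH·H2O (cat.), rt
Reagents that add atoms: methanol, CO (the OCH3 group; also supplied by trimethyl orthoformate, COC(OC)OC)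
Why: Acid-catalysed enol etherification of a cyclic 1,3-dione (vinylogous ester formation) should occur at the less hindered C1 carbonyl, remote from the quaternary carbon, leaving the C5 carbonyl free for the next addition.

Step 5
Reactants: 8 vinylogous ester; 9 vinylmagnesium bromide
Product: 11 methyl (1R)-2-ethenyl-1,3-dimethyl-4-oxocyclohex-2-ene-1-carboxylate, via tertiary allylic alcohol 10 (not isolated)
Conditions: vinylmagnesium bromide, THF, −78 to 0 °C; then 1 M HCl, rt
Reagents that add atoms: water, O
Why: Stork–Danheiser transposition, in which 1,2-addition of the vinyl Grignard reagent to the ketone of the vinylogous ester (the neighbouring ester is shielded by the quaternary carbon) and acid-mediated loss of water and methanol should give the 3-vinyl enone with the C5=C10 bond in place.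

Step 6
Reactants: 11 dienone
Product: 12 methyl (1R,4R)-2-ethenyl-4-hydroxy-1,3-dimethylcyclohex-2-ene-1-carboxylate
Conditions: (S)-Me-CBS oxazaborolidine [(3aS)-1-methyl-3,3-diphenyltetrahydro-1H,3H-pyrrolo[1,2-c][1,3,2]oxazaborole] (20 mol %), catecholborane, toluene, −78 °C
Reagents that add atoms: none
Why: Corey–Bakshi–Shibata reduction, in which the catalyst binds the ketone with the α-methylated alkenyl carbon as the large group and delivers hydride to one face, should give the (R)-carbinol, trans to the ester on the quaternary carbon, under catalyst control.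

Step 7
Reactants: 13 tert-butyldimethyl(prop-2-yn-1-yloxy)silane
Product: 14 4-[(tert-butyldimethylsilyl)oxy]but-2-ynoic acid
Conditions: n-BuLi, THF, −78 °C; CO2; then cold 1 M HCl to pH 3
Reagents that add atoms: carbon dioxide, O=C=O
Why: Deprotonation of the terminal alkyne and carboxylation of the lithium acetylide is a standard route to alkynoic acids and leaves the silyl ether untouched.

Step 8
Reactants: 12 dienol; 14 alkynoic acid
Product: 15 methyl (1R,4R)-4-({4-[(tert-butyldimethylsilyl)oxy]but-2-ynoyl}oxy)-2-ethenyl-1,3-dimethylcyclohex-2-ene-1-carboxylate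
Conditions: N,N'-dicyclohexylcarbodiimide, 4-(dimethylamino)pyridine (cat.), CH2Cl2, −20 to 0 °C
Reagents that add atoms: none
Why: Steglich esterification at low temperature should acylate the secondary allylic alcohol with retention at C1 and without ionising the dienylic carbinol or isomerising the ynoate.

Step 9
Reactants: 15 dienyl alkynoate
Product: 16 methyl (1R,4R,10R)-17-(tert-butyldimethylsilyloxy)-1,11-epoxy-11-oxo-12,13,14,15,16-pentanorlabda-5,8-dien-19-oate (tricyclic lactone; C11 carbonyl on C9, ring oxygen on C1)
Conditions: xylene (0.01 M, degassed), 2,6-di-tert-butyl-4-methylphenol (cat.), 140 °C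
Reagents that add atoms: none
Why: On heating, the alkynoate held on the C1 oxygen should add across the C10=C5–C6=C7 diene in a concerted, suprafacial [4+2] cycloaddition that forms C9–C10 and C7–C8 in one event; the closest known reaction type is the thermal intramolecular Diels–Alder reaction of 3-vinylcyclohex-2-enyl alkynoates, which gives angularly methylated tricyclic lactones. Ring B closes as a cyclohexa-1,4-diene by the cycloaddition itself (both new bonds lie in it), and the five-membered lactone closes through the same C9–C10 bond as a ring cis-fused to ring A, the three tether atoms (C1, O, C11) allowing no other mode. The one new stereocentre, quaternary C10, is controlled by the C1 carbinol centre: the short tether can bring C9 only onto the diene face that carries the C1 oxygen, so the C20 methyl goes to the opposite face, which is the face of the C19 ester because O1 and that ester were set trans. Only diene-face selectivity is needed, since the tether fixes the regiochemistry and an alkyne dienophile raises no endo/exo question. Dilution and the radical inhibitor suppress intermolecular addition and polymerisation, and the silyl ether is inert at this temperature.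

Step 10
Reactants: 16 tricyclic lactone
Product: 17 methyl (1R,4R,5S,10R)-17-(tert-butyldimethylsilyloxy)-1,11-epoxy-11-oxo-12,13,14,15,16-pentanorlabd-8-en-19-oate
Conditions: H2 (3 atm), PtO2 (cat.), EtOAc, rt
Reagents that add atoms: none
Why: Heterogeneous catalytic hydrogenation should reduce only the trisubstituted C5=C6 bond, the catalyst approaching the face opposite the C20 methyl and the axial C19 ester so that H5 ends up trans to C20 (trans-decalin), while the tetrasubstituted, conjugated C8=C9 bond is left.

Step 11
Reactants: 17 lactone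
Product: 18 methyl (1R,4R,5S,10R)-17-(tert-butyldimethylsilyloxy)-1,11-dihydroxy-12,13,14,15,16-pentanorlabd-8-en-19-oate
Conditions: LiBH4, THF, 0 °C to rt
Reagents that add atoms: none
Why: Chemoselective hydride reduction of a lactone, in which the strained cis-fused unsaturated lactone should be reduced by 1,2-addition (its β-carbon is fully substituted) to the allylic 1,4-diol well before the axial, neopentyl C19 methyl ester reacts.

Step 12
Reactants: 18 diol
Product: 19 methyl (1R,4R,5S,10R)-11-acetoxy-17-(tert-butyldimethylsilyloxy)-1-hydroxy-12,13,14,15,16-pentanorlabd-8-en-19-oate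
Conditions: Ac2O (1.1 equiv), pyridine, CH2Cl2, 0 °C
Reagents that add atoms: acetic anhydride, CC(=O)OC(C)=O
Why: Selective acylation of the primary allylic alcohol over the axial, neopentyl-type C1 alcohol installs the later allylic leaving group and keeps the 1,4-diol from closing to a cyclic ether once C11 is activated.

Step 13
Reactants: 19 hydroxy acetate
Product: 20 methyl (4R,5S,10R)-11-acetoxy-17-(tert-butyldimethylsilyloxy)-1-oxo-12,13,14,15,16-pentanorlabd-8-en-19-oate
Conditions: Dess–Martin periodinane, pyridine, CH2Cl2, rt
Reagents that add atoms: none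
Why: Dess–Martin oxidation of the hindered axial secondary alcohol should give the C1 ketone, which cannot enolise toward quaternary C10, so the C8=C9 bond stays where it is.

Step 14
Reactants: 20 keto acetate
Product: 21 methyl (1S,4R,5S,10R)-11-acetoxy-17-(tert-butyldimethylsilyloxy)-1-hydroxy-12,13,14,15,16-pentanorlabd-8-en-19-oate
Conditions: NaBH4, MeOH–THF, −20 to 0 °C
Reagents that add atoms: none
Why: Borohydride reduction of a cyclohexanone flanked by a quaternary carbon with an axial methyl should proceed by axial hydride attack on the face opposite C20, giving the equatorial alcohol cis to C20 and thereby inverting C1 relative to 19.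

Step 15
Reactants: 21 hydroxy acetate
Product: 22 methyl (1S,4R,5S,10R)-1,11-diacetoxy-17-(tert-butyldimethylsilyloxy)-12,13,14,15,16-pentanorlabd-8-en-19-oate
Conditions: Ac2O, Et3N, 4-(dimethylamino)pyridine (cat.), CH2Cl2, rt
Reagents that add atoms: acetic anhydride, CC(=O)OC(C)=O
Why: Nucleophile-catalysed acetylation installs the C1 acetate of the target, and any acetyl migration between O11 and O1 during step 14 converges on the same diacetate.

Step 16
Reactants: 22 diacetate; 23 but-1-en-3-yne
Product: 25 methyl (1S,4R,5S,10R,12E)-1-acetoxy-17-(tert-butyldimethylsilyloxy)labda-8,12,14-trien-19-oate, via dienylalane 24 (not isolated)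
Conditions: but-1-en-3-yne, Me3Al, Cp2ZrCl2 (25 mol %), (CH2Cl)2, rt; volatiles removed; then 22, Pd(PPh3)4 (5 mol %), THF, rt
Reagents that add atoms: trimethylaluminium, C[Al](C)C
Why: Zirconium-catalysed carboalumination adds methyl and aluminium syn across the alkyne to give the (E)-dienylalane, and palladium-catalysed allyl–alkenyl coupling (Negishi type) of the allylic acetate, ionised by zerovalent palladium with help from the Lewis-acidic alane, should join C11 to C12 at the primary allyl terminus with retention of alkene geometry, the non-allylic C1 acetate and the hindered ester not being ionised.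

Step 17
Reactants: 25 silyl ether
Product: 26 methyl (1S,4R,5S,10R,12E)-1-acetoxy-17-hydroxylabda-8,12,14-trien-19-oate
Conditions: Bu4NF, AcOH, THF, 0 °C to rt
Reagents that add atoms: none
Why: Fluoride-mediated cleavage of the primary silyl ether, buffered with acetic acid so that the acetate is not exposed to base, should free the C17 allylic alcohol.

Step 18
Reactants: 26 allylic alcohol
Product: 29 methyl (1S,4R,5S,9R,10S,12E)-1-acetoxylabda-8(17),12,14-trien-19-oate, via allylic sulfonylhydrazine 27 (not isolated), via allylic diazene 28 (not isolated)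
Conditions: PPh3, diethyl azodicarboxylate, THF, −30 °C (betaine preformed); 26; 2-nitrobenzenesulfonylhydrazide, −30 °C; then rt
Reagents that add atoms: none
Why: Reductive 1,3-transposition of an allylic alcohol through a monoalkyl diazene, in which Mitsunobu displacement at primary C17 by the sulfonylhydrazide, loss of 2-nitrobenzenesulfinic acid on warming and retro-ene loss of N2 move the alkene to C8=C17 and deliver hydrogen to C9 on the ring face opposite the axial C20 methyl, setting the 9R centre with C11 cis to C20, while preforming the betaine keeps free azodicarboxylate away from the side-chain diene.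

Compound list
1 | methyl 2-methyl-3-oxopentanoate | CCC(=O)C(C)C(=O)OC | starting material
2 | L-valine tert-butyl ester | CC(C)[C@H](N)C(=O)OC(C)(C)C | starting material
3 | methyl (2Z)-3-{[(2S)-1-tert-butoxy-3-methyl-1-oxobutan-2-yl]amino}-2-methylpent-2-enoate | CC/C(N[C@@H](C(C)C)C(=O)OC(C)(C)C)=C(C)/C(=O)OC | intermediate
4 | methyl acrylate | C=CC(=O)OC | starting material
5 | tert-butyl N-[(4R)-7-methoxy-4-(methoxycarbonyl)-4-methyl-7-(trimethylsilyloxy)hept-6-en-3-ylidene]-L-valinate (silyl ketene acetal imine) | CCC(=N[C@@H](C(C)C)C(=O)OC(C)(C)C)[C@](C)(C(=O)OC)CC=C(OC)O[Si](C)(C)C | intermediate (not isolated)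
6 | dimethyl (2R)-2-methyl-2-propanoylpentanedioate | CCC(=O)[C@](C)(C(=O)OC)CCC(=O)OC | intermediate
7 | methyl (1R)-1,3-dimethyl-2,4-dioxocyclohexane-1-carboxylate | CC1C(=O)CC[C@@](C)(C(=O)OC)C1=O | intermediate
8 | methyl (1R)-4-methoxy-1,3-dimethyl-2-oxocyclohex-3-ene-1-carboxylate | COC1=C(C)C(=O)[C@](C)(C(=O)OC)CC1 | intermediate
9 | vinylmagnesium bromide | C=C[Mg]Br | starting material
10 | methyl (1R)-2-ethenyl-2-hydroxy-4-methoxy-1,3-dimethylcyclohex-3-ene-1-carboxylate (tertiary allylic alcohol, C2 epimers) | COC1=C(C)C(O)(C=C)[C@](C)(C(=O)OC)CC1 | intermediate (not isolated)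
11 | methyl (1R)-2-ethenyl-1,3-dimethyl-4-oxocyclohex-2-ene-1-carboxylate | C=CC1=C(C)C(=O)CC[C@@]1(C)C(=O)OC | intermediate
12 | methyl (1R,4R)-2-ethenyl-4-hydroxy-1,3-dimethylcyclohex-2-ene-1-carboxylate | C=CC1=C(C)[C@H](O)CC[C@@]1(C)C(=O)OC | intermediate
13 | tert-butyldimethyl(prop-2-yn-1-yloxy)silane | C#CCO[Si](C)(C)C(C)(C)C | starting material
14 | 4-[(tert-butyldimethylsilyl)oxy]but-2-ynoic acid | OC(=O)C#CCO[Si](C)(C)C(C)(C)C | intermediate
15 | methyl (1R,4R)-4-({4-[(tert-butyldimethylsilyl)oxy]but-2-ynoyl}oxy)-2-ethenyl-1,3-dimethylcyclohex-2-ene-1-carboxylate | C=CC1=C(C)[C@H](OC(=O)C#CCO[Si](C)(C)C(C)(C)C)CC[C@@]1(C)C(=O)OC | intermediate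
16 | methyl (1R,4R,10R)-17-(tert-butyldimethylsilyloxy)-1,11-epoxy-11-oxo-12,13,14,15,16-pentanorlabda-5,8-dien-19-oate | COC(=O)[C@]1(C)CC[C@H]2OC(=O)C3=C(CO[Si](C)(C)C(C)(C)C)CC=C1[C@@]23C | intermediate
17 | methyl (1R,4R,5S,10R)-17-(tert-butyldimethylsilyloxy)-1,11-epoxy-11-oxo-12,13,14,15,16-pentanorlabd-8-en-19-oate | O=C1O[C@@H]2CC[C@@](C)(C(=O)OC)[C@H]3CCC(CO[Si](C)(C)C(C)(C)C)=C1[C@]23C | intermediate
18 | methyl (1R,4R,5S,10R)-17-(tert-butyldimethylsilyloxy)-1,11-dihydroxy-12,13,14,15,16-pentanorlabd-8-en-19-oate | OCC1=C(CO[Si](C)(C)C(C)(C)C)CC[C@H]2[C@@]1(C)[C@H](O)CC[C@@]2(C)C(=O)OC | intermediate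
19 | methyl (1R,4R,5S,10R)-11-acetoxy-17-(tert-butyldimethylsilyloxy)-1-hydroxy-12,13,14,15,16-pentanorlabd-8-en-19-oate | CC(=O)OCC1=C(CO[Si](C)(C)C(C)(C)C)CC[C@H]2[C@@]1(C)[C@H](O)CC[C@@]2(C)C(=O)OC | intermediate
20 | methyl (4R,5S,10R)-11-acetoxy-17-(tert-butyldimethylsilyloxy)-1-oxo-12,13,14,15,16-pentanorlabd-8-en-19-oate | CC(=O)OCC1=C(CO[Si](C)(C)C(C)(C)C)CC[C@H]2[C@@]1(C)C(=O)CC[C@@]2(C)C(=O)OC | intermediate
21 | methyl (1S,4R,5S,10R)-11-acetoxy-17-(tert-butyldimethylsilyloxy)-1-hydroxy-12,13,14,15,16-pentanorlabd-8-en-19-oate | CC(=O)OCC1=C(CO[Si](C)(C)C(C)(C)C)CC[C@H]2[C@@]1(C)[C@@H](O)CC[C@@]2(C)C(=O)OC | intermediate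
22 | methyl (1S,4R,5S,10R)-1,11-diacetoxy-17-(tert-butyldimethylsilyloxy)-12,13,14,15,16-pentanorlabd-8-en-19-oate | CC(=O)OCC1=C(CO[Si](C)(C)C(C)(C)C)CC[C@H]2[C@@]1(C)[C@@H](OC(C)=O)CC[C@@]2(C)C(=O)OC | intermediate
23 | but-1-en-3-yne | C=CC#C | starting material
24 | dimethyl[(1E)-2-methylbuta-1,3-dien-1-yl]alane | C=C/C(C)=C/[Al](C)C | intermediate (not isolated)
25 | methyl (1S,4R,5S,10R,12E)-1-acetoxy-17-(tert-butyldimethylsilyloxy)labda-8,12,14-trien-19-oate | C=C/C(C)=C/CC1=C(CO[Si](C)(C)C(C)(C)C)CC[C@H]2[C@@]1(C)[C@@H](OC(C)=O)CC[C@@]2(C)C(=O)OC | intermediate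
26 | methyl (1S,4R,5S,10R,12E)-1-acetoxy-17-hydroxylabda-8,12,14-trien-19-oate | C=C/C(C)=C/CC1=C(CO)CC[C@H]2[C@@]1(C)[C@@H](OC(C)=O)CC[C@@]2(C)C(=O)OC | intermediate
27 | methyl (1S,4R,5S,10R,12E)-1-acetoxy-17-[1-(2-nitrobenzenesulfonyl)hydrazin-1-yl]labda-8,12,14-trien-19-oate | C=C/C(C)=C/CC1=C(CN(N)S(=O)(=O)c3ccccc3[N+](=O)[O-])CC[C@H]2[C@@]1(C)[C@@H](OC(C)=O)CC[C@@]2(C)C(=O)OC | intermediate (not isolated)
28 | methyl (1S,4R,5S,10R,12E)-1-acetoxy-17-diazenyllabda-8,12,14-trien-19-oate | C=C/C(C)=C/CC1=C(CN=N)CC[C@H]2[C@@]1(C)[C@@H](OC(C)=O)CC[C@@]2(C)C(=O)OC | intermediate (not isolated)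
29 | methyl (1S,4R,5S,9R,10S,12E)-1-acetoxylabda-8(17),12,14-trien-19-oate | C=C/C(C)=C/C[C@@H]1C(=C)CC[C@H]2[C@@]1(C)[C@@H](OC(C)=O)CC[C@@]2(C)C(=O)OC | target

Total step count: 18. Longest linear sequence: 17 steps (steps 1–6 and 8–18); step 7 is a one-step side branch.

Steps most likely to fail

Step 10. Hydrogen uptake at the C5=C6 bond, which lies between two quaternary carbons, may be slow; the bond may also migrate on the catalyst before it is reduced, and delivery to the wrong face would give the cis-decalin. Fallback: setting out from 16, 1,8-diazabicyclo[5.4.0]undec-7-ene in toluene at 60 °C should move the isolated alkene into conjugation through the extended lactone enolate. Protonation at C5 under equilibrating conditions should give the trans-fused conjugated dienyl lactone methyl (1R,4R,5S,10R)-17-(tert-butyldimethylsilyloxy)-1,11-epoxy-11-oxo-12,13,14,15,16-pentanorlabda-6,8-dien-19-oate F1. Diimide (from 2-nitrobenzenesulfonylhydrazide and Et3N, CH2Cl2, rt) should then saturate only the disubstituted C6=C7 bond, and the route is rejoined at 17.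

Step 16. Ionisation of an allylic acetate on a tetrasubstituted alkene may be sluggish, and the aluminium reagents may meanwhile attack the acetate or ester groups. Fallback: setting out from 22, brief methanolysis (K2CO3, MeOH, 0 °C) should remove only the primary allylic acetate and give methyl (1S,4R,5S,10R)-1-acetoxy-17-(tert-butyldimethylsilyloxy)-11-hydroxy-12,13,14,15,16-pentanorlabd-8-en-19-oate F2. Appel bromination (CBr4, PPh3, CH2Cl2, 0 °C) should then give the allylic bromide methyl (1S,4R,5S,10R)-1-acetoxy-11-bromo-17-(tert-butyldimethylsilyloxy)-12,13,14,15,16-pentanorlabd-8-en-19-oate F3. Separately, alane 24 is quenched with I2 to (1E)-1-iodo-2-methylbuta-1,3-diene F4, which with t-BuLi at −78 °C and then Bu3SnCl should give tributyl[(1E)-2-methylbuta-1,3-dien-1-yl]stannane F5. Stille coupling of the bromide with this stannane (Pd2(dba)3, AsPh3, THF, 50 °C) under neutral conditions comes back to the route at 25.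

Step 18. Hydrogen transfer from the diazene to C9 may not discriminate the two ring faces well enough, and the azodicarboxylate may be consumed by cycloaddition with the side-chain diene. Fallback: setting out from 26, formylation (acetic formic anhydride, pyridine, 0 °C) should give the allylic formate methyl (1S,4R,5S,10R,12E)-1-acetoxy-17-(formyloxy)labda-8,12,14-trien-19-oate F6. Zerovalent palladium generated from Pd(OAc)2 and PBu3 (THF, rt to reflux) should ionise it, lose CO2 and pass hydride from the metal, held on the allyl face opposite C20, to the more substituted terminus C9, which arrives at 29 directly.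

Further compounds
F1 | step 10 | methyl (1R,4R,5S,10R)-17-(tert-butyldimethylsilyloxy)-1,11-epoxy-11-oxo-12,13,14,15,16-pentanorlabda-6,8-dien-19-oate | O=C1O[C@@H]2CC[C@@](C)(C(=O)OC)[C@H]3C=CC(CO[Si](C)(C)C(C)(C)C)=C1[C@]23C
F2 | step 16 | methyl (1S,4R,5S,10R)-1-acetoxy-17-(tert-butyldimethylsilyloxy)-11-hydroxy-12,13,14,15,16-pentanorlabd-8-en-19-oate | OCC1=C(CO[Si](C)(C)C(C)(C)C)CC[C@H]2[C@@]1(C)[C@@H](OC(C)=O)CC[C@@]2(C)C(=O)OC
F3 | step 16 | methyl (1S,4R,5S,10R)-1-acetoxy-11-bromo-17-(tert-butyldimethylsilyloxy)-12,13,14,15,16-pentanorlabd-8-en-19-oate | BrCC1=C(CO[Si](C)(C)C(C)(C)C)CC[C@H]2[C@@]1(C)[C@@H](OC(C)=O)CC[C@@]2(C)C(=O)OC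
F4 | step 16 | (1E)-1-iodo-2-methylbuta-1,3-diene | C=C/C(C)=C/I
F5 | step 16 | tributyl[(1E)-2-methylbuta-1,3-dien-1-yl]stannane | C=C/C(C)=C/[Sn](CCCC)(CCCC)CCCC
F6 | step 18 | methyl (1S,4R,5S,10R,12E)-1-acetoxy-17-(formyloxy)labda-8,12,14-trien-19-oate | C=C/C(C)=C/CC1=C(COC=O)CC[C@H]2[C@@]1(C)[C@@H](OC(C)=O)CC[C@@]2(C)C(=O)OC
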